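One amount barely moves between the two earlier runs: the target at the end, counted as a concentration and not as a percent.

| flask | substrate | free enzyme | temperature | remark | time |
|---|---|---|---|---|---|
| teal | 0.068 M | 5 µM | 20 °C | run made earlier |  |
| grey | 0.23 M | 5 µM | 31 °C | run made earlier |  |
| north | 0.20 M | 5.0 µM | 25 °C |  | 10 d |
| north-west | 0.050 M | 5.0 µM | 25 °C |  | 5.0 d |

| run | time / d | target / % | substrate / % |
|---|---|---|---|
| teal | 0.625 | 5.4 | 94.6 |
| teal | 1.25 | 6.9 | 92.9 |
| teal | 2.00 | 8.0 | 92.0 |
| teal | 3.00 | 9.9 | 90.8 |
| teal | 4.00 | 10.4 | 90.3 |
| grey | 0.333 | 1.6 | 97.9 |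
| grey | 0.833 | 2.8 | 97.6 |
| grey | 1.67 | 3.5 | 96.9 |
| grey | 2.50 | 3.5 | 96.3 |
| grey | 4.00 | 3.5 | 96.5 |

(each reading ± 0.3 percentage points)

* the flask that ends with the higher amount of target, in percent of the substrate charged, or "neither" when 2 percentage points or less lies between them (north / north-west / neither)
* final target, as a percentage of the substrate charged, in north
* final target, as a percentage of the substrate charged, in north-west

Teal ends at 10.4 % of a 0.068 M charge, which is 7.07 mM. Grey ends at 3.5 % of a 0.23 M charge, which is 8.05 mM. The charges differ by a factor of 3.38. The concentrations reached differ by a factor of 1.14.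

Two chemists read this differently. The first holds that free enzyme makes a set concentration of target before it stops, whatever the charge. My own reckoning takes the mean, 7.56 mM, as that ceiling for 5.0 µM of free enzyme. Per enzyme, this is the total turnover number. Dividing the ceiling by the charge gives 3.78 % in north and 15.1 % in north-west. Her forecast differs from this division: it expects about 8 mM in north and 7 mM in north-west, so 4 % and 14 %, and it names north-west. In her words: “The near-constant absolute yield points to the enzyme dying after a set number of turnovers”.

The second chemist holds that the rate is first order in substrate and in free enzyme. In that view the percent reached does not depend on the charge. He puts grey's low percent down to its warmth, 31 °C against 20 °C. At 25 °C he expects about 6.95 % in both flasks. Teal still rose from 9.9 % to 10.4 % at its end, and north runs twice as long as north-west, so he says north.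

The simulation gives 13.5 % in north-west, higher than the 5.25 % in north. The forecast held.

    free enzyme → unfolded enzyme (k = 5.59 × 10⁻⁷ s⁻¹, Ea = 216 kJ mol⁻¹)
    substrate + free enzyme → target + free enzyme, rate k2*[substrate]*[free enzyme]/(1 + ([substrate]/Km2)) (25.0 mM, k = 3.00 M⁻¹ s⁻¹, Ea = 40.0 kJ mol⁻¹)
    2 free enzyme → spent catalyst (k = 14.6 M⁻¹ s⁻¹, Ea = 40.0 kJ mol⁻¹)
    (constants at 25 °C)

The ceiling is no constant: north holds 10.5 mM and north-west 6.76 mM, against 7.56 mM. Still, the gap is 8.3 percentage points, with a margin of 2 points. North-west falls short of full conversion mainly because of the step from two free enzyme to spent catalyst: without that step it gives 97.8 %, not 13.5 %. The term in substrate below the line of the rate law is part of why north-west wins: without it, north gives 37.8 % and north-west 34.0 %, the second chemist's order. The rate law comes close to his first order where substrate lies far below 25.0 mM. For a neighbour flask, north-west with 0.12 M of substrate, the ceiling gives 6.30 % and the flask gives 7.12 %.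

Readings and results stem from a simulated flask with made-up constants; scatter was added.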